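**Retrosynthetic overview**

- Feature: ring A is a benzene ring whose six carbons carry, in sequence, OCH3, CH3, OH, isobutyryl, OH and the CH2 bridge, so only the oxygen between the methyl-bearing and the bridge-bearing carbon is an ether. A methoxyalkyne (the C–OCH3 and C–CH3 carbons) and a 3-alkoxycyclobutenone (the other two oxygenated carbons, the bridge carbon and the one CH) bring in all three oxygens already told apart.
- Mallopallidol ⇐ hydrogenolysis of three benzyl ethers ⇐ Friedel–Crafts isobutyrylation at the only free CH of ring A ⇐ tribenzylated diarylmethane phenol.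
- Ring A ⇐ thermal benzannulation of a 3-benzyloxy-2-(chromanylmethyl)cyclobutenone with 1-methoxyprop-1-yne (alkyne from trichloroethylene).
- Cyclobutenone ⇐ O-benzylation ⇐ reductive C-alkylation of cyclobutane-1,3-dione (from two molecules of ethoxyacetylene) with the ring B aldehyde ⇐ benzylation and formylation of 5,7-dihydroxy-2,2,6-trimethylchroman-4-one ⇐ 2-methylphloroglucinol + 3-methylbut-2-enoic acid.
- Ring order: ring B is bought as the phloroglucinol, ring C (the dihydropyranone) is closed first, the four-membered ring is made separately and joined on, and ring A is formed last.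

Key step: step 10

Remark: the target has no stereocentre, so no stereocontrol is needed.
Remark: in step 3 ring C can close through either hydroxyl ortho to the new ketone, so the 8-methyl isomer is expected alongside the wanted 6-methyl isomer; only the latter is carried on.

**Route**

Step 1
Reactants: 1 ethoxyacetylene
Product: 3 3-ethoxycyclobut-2-en-1-one, via ketene 2 (not isolated)
Conditions: 1 (2 mol per mol of 3, commercial solution in hexanes), sealed pressure vessel, 100–120 °C; distillation
Reagents that add atoms: ethoxyacetylene (second molecule), CCOC#C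
Why: Two molecules of 1 are consumed per molecule of 3 in a thermal dimerisation of the 1-alkynyl ether, in which one molecule loses ethylene by a retro-ene reaction to give ketene 2 and the carbonyl carbon of 2 is then attacked by the nucleophilic CH carbon of the second molecule in a regioselective ketene–alkoxyalkyne [2+2] cycloaddition.

Step 2
Reactants: 3 3-ethoxycyclobut-2-en-1-one
Product: 4 cyclobutane-1,3-dione
Conditions: cold aq. H2SO4, 0 °C; continuous extraction with CH2Cl2
Reagents that add atoms: water, O
Why: Acid hydrolysis of the enol ether of a vinylogous ester (C-protonation, addition of water, loss of ethanol) should give the dione, which is isolated without base and used promptly because it is a strong carbon acid prone to self-condensation.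

Step 3
Reactants: 5 2-methylphloroglucinol, 6 3-methylbut-2-enoic acid
Product: 8 5,7-dihydroxy-2,2,6-trimethylchroman-4-one, via aryl enone 7 (not isolated)
Conditions: Eaton's reagent (P2O5 in MeSO3H), 70 °C
Reagents that add atoms: none
Why: Friedel–Crafts acylation at one of the two equivalent free ring carbons gives enone 7, which closes ring C by acid-mediated oxa-Michael addition; closure through the hydroxyl para to the methyl group gives 8, which is separated from the 8-methyl isomer, and the unwanted isomer can be returned to the same acid, where retro-oxa-Michael opening (Wessely–Moser-type equilibration) should regenerate the mixture.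

Step 4
Reactants: 8 5,7-dihydroxy-2,2,6-trimethylchroman-4-one
Product: 10 5,7-dihydroxy-2,2,6-trimethyl-4-oxochroman-8-carbaldehyde, via aryl iminium chloride 9 (not isolated)
Conditions: POCl3, DMF, MeCN, 0 °C to rt; then H2O, 50 °C
Reagents that add atoms: N,N-dimethylformamide, CN(C)C=O; water, O
Why: Vilsmeier–Haack formylation can only occur at C8, the single unsubstituted carbon of the phloroglucinol-type ring B, which reacts well below the temperature at which the hydrogen-bonded chromanone carbonyl would be attacked; hydrolysis of iminium salt 9 releases the aldehyde.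

Step 5
Reactants: 10 5,7-dihydroxy-2,2,6-trimethyl-4-oxochroman-8-carbaldehyde
Product: 11 5,7-bis(benzyloxy)-2,2,6-trimethyl-4-oxochroman-8-carbaldehyde
Conditions: BnBr (3 equiv), K2CO3, DMF, 60 °C
Reagents that add atoms: benzyl bromide, BrCc1ccccc1
Why: Williamson etherification of both phenols (each hydrogen-bonded to a carbonyl, hence warm DMF and excess bromide) protects ring B so that no phenol can later trap a ketene, and no free ring carbon remains for C-benzylation.

Step 6
Reactants: 4 cyclobutane-1,3-dione, 11 5,7-bis(benzyloxy)-2,2,6-trimethyl-4-oxochroman-8-carbaldehyde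
Product: 13 2-{[5,7-bis(benzyloxy)-2,2,6-trimethyl-4-oxochroman-8-yl]methyl}-3-hydroxycyclobut-2-en-1-one, via arylidene dione 12 (not isolated)
Conditions: Hantzsch ester (diethyl 2,6-dimethyl-1,4-dihydropyridine-3,5-dicarboxylate, 1.1 equiv), L-proline (20 mol %), MeCN, rt
Reagents that add atoms: none
Why: Three-component reductive alkylation, in which proline-catalysed Knoevenagel condensation of the strongly C–H acidic cyclic 1,3-dione with the aldehyde gives the electron-poor arylidene dione 12, which is reduced in situ by hydride transfer from the Hantzsch ester to the mono-C-alkylated dione, isolated as its enol.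

Step 7
Reactants: 13 2-{[5,7-bis(benzyloxy)-2,2,6-trimethyl-4-oxochroman-8-yl]methyl}-3-hydroxycyclobut-2-en-1-one
Product: 14 3-(benzyloxy)-2-{[5,7-bis(benzyloxy)-2,2,6-trimethyl-4-oxochroman-8-yl]methyl}cyclobut-2-en-1-one
Conditions: BnOH, PPh3, DIAD, THF, 0 °C to rt
Reagents that add atoms: benzyl alcohol, OCc1ccccc1
Why: Mitsunobu alkylation of the strongly acidic enol (a vinylogous carboxylic acid) should take place on oxygen, and because the dione is symmetrical either oxygen gives the same 2-substituted 3-benzyloxycyclobutenone.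

Step 8
Reactants: 15 trichloroethylene
Product: 17 (E)-1,2-dichloro-1-methoxyethene, via dichloroacetylene 16 (not isolated)
Conditions: NaOMe, MeOH–THF, 0 to 60 °C; distillation
Reagents that add atoms: sodium methoxide, [Na+].[O-]C
Why: Methoxide dehydrochlorinates trichloroethylene to dichloroacetylene 16, to which methoxide and methanol add in anti fashion to give the (E)-dichlorovinyl ether (elimination–addition).

Step 9
Reactants: 17 (E)-1,2-dichloro-1-methoxyethene
Product: 20 1-methoxyprop-1-yne, via chloro(methoxy)ethyne 18 (not isolated), via lithium methoxyacetylide 19 (not isolated)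
Conditions: n-BuLi (2.2 equiv), Et2O, −78 to −40 °C; then MeI, DMPU, −78 °C to rt; co-distilled and used as an assayed hydrocarbon solution
Reagents that add atoms: iodomethane, CI
Why: n-BuLi removes the vinylic proton and lithium chloride is lost to give chloroalkyne 18, lithium–chlorine exchange with the second equivalent gives acetylide 19, and C-methylation with MeI gives the ynol ether (dichlorovinyl ether route to alkoxyalkynes).

Step 10
Reactants: 14 3-(benzyloxy)-2-{[5,7-bis(benzyloxy)-2,2,6-trimethyl-4-oxochroman-8-yl]methyl}cyclobut-2-en-1-one, 20 1-methoxyprop-1-yne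
Product: 25 5,7-bis(benzyloxy)-8-{[6-(benzyloxy)-4-hydroxy-2-methoxy-3-methylphenyl]methyl}-2,2,6-trimethylchroman-4-one, via vinylketene 21 (not isolated), via vinylcyclobutenone 22 (not isolated), via dienylketene 23 (not isolated), via cyclohexadienone 24 (not isolated)
Conditions: 20 (3–5 equiv), toluene, sealed tube, 120–140 °C; then K2CO3, MeOH, rt
Reagents that add atoms: none
Why: Proposed new method: heating should open the cyclobutenone by four-electron electrocyclic cleavage of its C1–C4 bond to the 3-benzyloxy vinylketene 21, whose ketene carbon is attacked by the methyl-bearing carbon of the ynol ether in a [2+2] cycloaddition giving vinylcyclobutenone 22; a second four-electron opening gives dienylketene 23, which closes ring A by a thermal six-electron electrocyclisation (bond between the ketene carbon and the former CH2 carbon of the cyclobutenone) and tautomerises through 24 to phenol 25. The closest known reaction is the Danheiser benzannulation of 3-alkyl- or 3-aryl-cyclobutenones with alkoxyalkynes; a 3-alkoxycyclobutenone is not established in this role, because its vinylogous-ester conjugation stabilises the four-membered ring and should raise the temperature of the first opening, hence 120–140 °C instead of about 80 °C. No stereocentre is formed. The one selectivity needed is the regiochemistry of the ketene–alkyne cycloaddition, and the polarisation of the ynol ether secures it by making the methyl-bearing carbon the nucleophile, which places OCH3 next to the bridge carbon and C–CH3 next to the new hydroxyl. In 21 the benzyloxy group is cross-conjugated and should not quench the ketene, the chromanone and the aryl benzyl ethers are thermally inert, and the K2CO3/MeOH treatment returns any product phenol that has been acylated by a ketene.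

Step 11
Reactants: 25 5,7-bis(benzyloxy)-8-{[6-(benzyloxy)-4-hydroxy-2-methoxy-3-methylphenyl]methyl}-2,2,6-trimethylchroman-4-one
Product: 26 5,7-bis(benzyloxy)-8-{[6-(benzyloxy)-4-hydroxy-2-methoxy-3-methyl-5-(2-methylpropanoyl)phenyl]methyl}-2,2,6-trimethylchroman-4-one
Conditions: i-PrCOCl (1.5 equiv), TiCl4 (2.2 equiv), CH2Cl2, −40 to 0 °C; aq. HCl work-up
Reagents that add atoms: 2-methylpropanoyl chloride, CC(C)C(Cl)=O
Why: Friedel–Crafts acylation ortho to the free phenol (through its titanium phenoxide) can occur only at the single unsubstituted carbon of ring A, activated by the ortho hydroxyl, the ortho benzyloxy and the para methoxy group, while ring B is fully substituted and the benzyl phenyl rings are far less nucleophilic.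

Step 12
Reactants: 26 5,7-bis(benzyloxy)-8-{[6-(benzyloxy)-4-hydroxy-2-methoxy-3-methyl-5-(2-methylpropanoyl)phenyl]methyl}-2,2,6-trimethylchroman-4-one
Product: 27 mallopallidol
Conditions: H2 (1 atm), Pd/C (10 wt%), EtOAc–MeOH, rt
Reagents that add atoms: none
Why: Catalytic hydrogenolysis cleaves the three aryl benzyl ethers under neutral conditions that should leave the two aryl ketones, the methyl ether and the diarylmethane bridge untouched.

**Compound list**

1 | ethoxyacetylene (ethoxyethyne) | CCOC#C | starting material
2 | ketene (ethenone) | C=C=O | intermediate (not isolated)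
3 | 3-ethoxycyclobut-2-en-1-one | CCOC1=CC(=O)C1 | intermediate
4 | cyclobutane-1,3-dione | O=C1CC(=O)C1 | intermediate
5 | 2-methylphloroglucinol (2-methylbenzene-1,3,5-triol) | Cc1c(O)cc(O)cc1O | starting material
6 | 3-methylbut-2-enoic acid | CC(C)=CC(=O)O | starting material
7 | 3-methyl-1-(2,4,6-trihydroxy-3-methylphenyl)but-2-en-1-one | CC(C)=CC(=O)c1c(O)cc(O)c(C)c1O | intermediate (not isolated)
8 | 5,7-dihydroxy-2,2,6-trimethylchroman-4-one | O=C1CC(C)(C)Oc2cc(O)c(C)c(O)c21 | intermediate
9 | N-[(5,7-dihydroxy-2,2,6-trimethyl-4-oxochroman-8-yl)methylidene]-N-methylmethanaminium chloride | C[N+](C)=Cc1c(O)c(C)c(O)c2c1OC(C)(C)CC2=O.[Cl-] | intermediate (not isolated)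
10 | 5,7-dihydroxy-2,2,6-trimethyl-4-oxochroman-8-carbaldehyde | O=Cc1c(O)c(C)c(O)c2c1OC(C)(C)CC2=O | intermediate
11 | 5,7-bis(benzyloxy)-2,2,6-trimethyl-4-oxochroman-8-carbaldehyde | O=Cc1c(OCc2ccccc2)c(C)c(OCc2ccccc2)c2c1OC(C)(C)CC2=O | intermediate
12 | 2-{[5,7-bis(benzyloxy)-2,2,6-trimethyl-4-oxochroman-8-yl]methylidene}cyclobutane-1,3-dione | O=C1CC(=O)C1=Cc1c(OCc2ccccc2)c(C)c(OCc2ccccc2)c2c1OC(C)(C)CC2=O | intermediate (not isolated)
13 | 2-{[5,7-bis(benzyloxy)-2,2,6-trimethyl-4-oxochroman-8-yl]methyl}-3-hydroxycyclobut-2-en-1-one | O=C1CC(O)=C1Cc1c(OCc2ccccc2)c(C)c(OCc2ccccc2)c2c1OC(C)(C)CC2=O | intermediate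
14 | 3-(benzyloxy)-2-{[5,7-bis(benzyloxy)-2,2,6-trimethyl-4-oxochroman-8-yl]methyl}cyclobut-2-en-1-one | O=C1CC(OCc2ccccc2)=C1Cc1c(OCc2ccccc2)c(C)c(OCc2ccccc2)c2c1OC(C)(C)CC2=O | intermediate
15 | trichloroethylene | ClC=C(Cl)Cl | starting material
16 | dichloroacetylene | ClC#CCl | intermediate (not isolated)
17 | (E)-1,2-dichloro-1-methoxyethene | CO/C(Cl)=C\Cl | intermediate
18 | 1-chloro-2-methoxyethyne | COC#CCl | intermediate (not isolated)
19 | lithium methoxyacetylide | [Li]C#COC | intermediate (not isolated)
20 | 1-methoxyprop-1-yne | COC#CC | intermediate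
21 | 3-(benzyloxy)-2-{[5,7-bis(benzyloxy)-2,2,6-trimethyl-4-oxochroman-8-yl]methyl}buta-1,3-dien-1-one | C=C(OCc1ccccc1)C(=C=O)Cc1c(OCc2ccccc2)c(C)c(OCc2ccccc2)c2c1OC(C)(C)CC2=O | intermediate (not isolated)
22 | 4-[1-(benzyloxy)ethenyl]-4-{[5,7-bis(benzyloxy)-2,2,6-trimethyl-4-oxochroman-8-yl]methyl}-3-methoxy-2-methylcyclobut-2-en-1-one (racemic) | COC1=C(C)C(=O)C1(Cc1c(OCc2ccccc2)c(C)c(OCc2ccccc2)c2c1OC(C)(C)CC2=O)C(=C)OCc1ccccc1 | intermediate (not isolated)
23 | (3E)-5-(benzyloxy)-4-{[5,7-bis(benzyloxy)-2,2,6-trimethyl-4-oxochroman-8-yl]methyl}-3-methoxy-2-methylhexa-1,3,5-trien-1-one | O=C=C(C)/C(OC)=C(\C(OCc1ccccc1)=C)Cc1c(OCc2ccccc2)c(C)c(OCc2ccccc2)c2c1OC(C)(C)CC2=O | intermediate (not isolated)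
24 | 5-(benzyloxy)-4-{[5,7-bis(benzyloxy)-2,2,6-trimethyl-4-oxochroman-8-yl]methyl}-3-methoxy-2-methylcyclohexa-2,4-dien-1-one | COC1=C(C)C(=O)CC(OCc2ccccc2)=C1Cc1c(OCc2ccccc2)c(C)c(OCc2ccccc2)c2c1OC(C)(C)CC2=O | intermediate (not isolated)
25 | 5,7-bis(benzyloxy)-8-{[6-(benzyloxy)-4-hydroxy-2-methoxy-3-methylphenyl]methyl}-2,2,6-trimethylchroman-4-one | COc1c(C)c(O)cc(OCc2ccccc2)c1Cc1c(OCc2ccccc2)c(C)c(OCc2ccccc2)c2c1OC(C)(C)CC2=O | intermediate
26 | 5,7-bis(benzyloxy)-8-{[6-(benzyloxy)-4-hydroxy-2-methoxy-3-methyl-5-(2-methylpropanoyl)phenyl]methyl}-2,2,6-trimethylchroman-4-one | COc1c(C)c(O)c(C(=O)C(C)C)c(OCc2ccccc2)c1Cc1c(OCc2ccccc2)c(C)c(OCc2ccccc2)c2c1OC(C)(C)CC2=O | intermediate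
27 | mallopallidol, 8-{[2,4-dihydroxy-6-methoxy-5-methyl-3-(2-methylpropanoyl)phenyl]methyl}-5,7-dihydroxy-2,2,6-trimethylchroman-4-one | COc1c(C)c(O)c(C(=O)C(C)C)c(O)c1Cc1c(O)c(C)c(O)c2c1OC(C)(C)CC2=O | target

**Step count and risk**

Total step count: 12. Longest linear sequence: 8 steps (steps 3, 4, 5, 6, 7, 10, 11, 12, from 5 to 27).

Steps most likely to fail:

1. Step 10 (benzannulation). The first electrocyclic opening may be too slow, because the 3-benzyloxy group stabilises the cyclobutenone as a vinylogous ester. At the temperature then required the ynol ether may oligomerise, or the vinylketene may dimerise before it meets the alkyne. The fallback gives up the annulation and joins a finished ring A to ring B by the classical aminomethyl (Mannich) coupling of phloroglucinols; it sets out from 8 (with ring A made from 5) and comes back to the route at 27. Friedel–Crafts acylation of 5 with 2-methylpropanoyl chloride and AlCl3 in nitrobenzene should give 2-methyl-1-(2,4,6-trihydroxy-3-methylphenyl)propan-1-one F1. Dimethyl sulfate (1 equiv) with K2CO3 in acetone should methylate the one hydroxyl that is not hydrogen-bonded to the ketone, giving 1-(2,6-dihydroxy-4-methoxy-3-methylphenyl)-2-methylpropan-1-one F2. Chromanone 8 with N,N-dimethylmethyleneiminium iodide (Eschenmoser's salt) should give the Mannich base 8-[(dimethylamino)methyl]-5,7-dihydroxy-2,2,6-trimethylchroman-4-one F3. Heating F3 with F2 in dioxane should expel dimethylamine to the ortho-quinone methide 5-hydroxy-2,2,6-trimethyl-8-methylidene-2,3-dihydrochromene-4,7-dione F4 (not isolated), which is captured by the only free ring carbon of F2 to give 27 directly.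

2. Step 6 (reductive alkylation). The strained, strongly acidic dione 4 may self-condense under amine catalysis, and a second molecule of 4 may add to the arylidene intermediate faster than hydride reaches the doubly ortho-substituted benzylidene carbon. The fallback avoids free 4 and builds the four-membered ring on the side chain; it sets out from 11 and comes back at 13. Reductive alkylation of Meldrum's acid with 11 (Hantzsch ester, L-proline) should pass through the arylidene Meldrum's acid 5-{[5,7-bis(benzyloxy)-2,2,6-trimethyl-4-oxochroman-8-yl]methylidene}-2,2-dimethyl-1,3-dioxane-4,6-dione F5 (not isolated) to 5-{[5,7-bis(benzyloxy)-2,2,6-trimethyl-4-oxochroman-8-yl]methyl}-2,2-dimethyl-1,3-dioxane-4,6-dione F6. Heating F6 in aqueous pyridine should give 3-[5,7-bis(benzyloxy)-2,2,6-trimethyl-4-oxochroman-8-yl]propanoic acid F7. Oxalyl chloride with catalytic DMF should give the acid chloride 3-[5,7-bis(benzyloxy)-2,2,6-trimethyl-4-oxochroman-8-yl]propanoyl chloride F8. Triethylamine in the presence of ethoxyacetylene 1 should generate the aldoketene 3-[5,7-bis(benzyloxy)-2,2,6-trimethyl-4-oxochroman-8-yl]prop-1-en-1-one F9 (not isolated), which undergoes [2+2] cycloaddition to 4-{[5,7-bis(benzyloxy)-2,2,6-trimethyl-4-oxochroman-8-yl]methyl}-3-ethoxycyclobut-2-en-1-one F10. Dilute aqueous acid should hydrolyse F10 to the same 2-substituted dione enol 13.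

3. Step 11 (acylation). TiCl4 may chelate between a carbonyl and a neighbouring benzyloxy group (the chromanone carbonyl and its peri ether, or the new ketone and its ortho ether) and cleave benzyl ethers, and the benzyl cations released may alkylate ring A before it is acylated. The fallback reverses the order of the last two operations; it sets out from 25 and comes back at 27. Hydrogenolysis of 25 (H2, Pd/C, EtOAc–MeOH) should give 8-[(2,4-dihydroxy-6-methoxy-5-methylphenyl)methyl]-5,7-dihydroxy-2,2,6-trimethylchroman-4-one F11. C-acylation of F11 with 2-methylpropanoic acid and BF3·OEt2 at 60–80 °C should then occur at the only unsubstituted aromatic carbon in the molecule and give 27, any O-acyl groups being lost on aqueous work-up.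

Further compounds
F1 | step 10 | 2-methyl-1-(2,4,6-trihydroxy-3-methylphenyl)propan-1-one | CC(C)C(=O)c1c(O)cc(O)c(C)c1O
F2 | step 10 | 1-(2,6-dihydroxy-4-methoxy-3-methylphenyl)-2-methylpropan-1-one | COc1cc(O)c(C(=O)C(C)C)c(O)c1C
F3 | step 10 | 8-[(dimethylamino)methyl]-5,7-dihydroxy-2,2,6-trimethylchroman-4-one | CN(C)Cc1c(O)c(C)c(O)c2c1OC(C)(C)CC2=O
F4 | step 10 | 5-hydroxy-2,2,6-trimethyl-8-methylidene-2,3-dihydrochromene-4,7-dione (ortho-quinone methide from F3, not isolated) | C=C1C(=O)C(C)=C(O)C2=C1OC(C)(C)CC2=O
F5 | step 6 | 5-{[5,7-bis(benzyloxy)-2,2,6-trimethyl-4-oxochroman-8-yl]methylidene}-2,2-dimethyl-1,3-dioxane-4,6-dione (not isolated) | CC1(C)OC(=O)C(=Cc2c(OCc3ccccc3)c(C)c(OCc3ccccc3)c3c2OC(C)(C)CC3=O)C(=O)O1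
F6 | step 6 | 5-{[5,7-bis(benzyloxy)-2,2,6-trimethyl-4-oxochroman-8-yl]methyl}-2,2-dimethyl-1,3-dioxane-4,6-dione | CC1(C)OC(=O)C(Cc2c(OCc3ccccc3)c(C)c(OCc3ccccc3)c3c2OC(C)(C)CC3=O)C(=O)O1
F7 | step 6 | 3-[5,7-bis(benzyloxy)-2,2,6-trimethyl-4-oxochroman-8-yl]propanoic acid | OC(=O)CCc1c(OCc2ccccc2)c(C)c(OCc2ccccc2)c2c1OC(C)(C)CC2=O
F8 | step 6 | 3-[5,7-bis(benzyloxy)-2,2,6-trimethyl-4-oxochroman-8-yl]propanoyl chloride | ClC(=O)CCc1c(OCc2ccccc2)c(C)c(OCc2ccccc2)c2c1OC(C)(C)CC2=O
F9 | step 6 | 3-[5,7-bis(benzyloxy)-2,2,6-trimethyl-4-oxochroman-8-yl]prop-1-en-1-one (not isolated) | O=C=CCc1c(OCc2ccccc2)c(C)c(OCc2ccccc2)c2c1OC(C)(C)CC2=O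
F10 | step 6 | 4-{[5,7-bis(benzyloxy)-2,2,6-trimethyl-4-oxochroman-8-yl]methyl}-3-ethoxycyclobut-2-en-1-one (racemic) | CCOC1=CC(=O)C1Cc1c(OCc2ccccc2)c(C)c(OCc2ccccc2)c2c1OC(C)(C)CC2=O
F11 | step 11 | 8-[(2,4-dihydroxy-6-methoxy-5-methylphenyl)methyl]-5,7-dihydroxy-2,2,6-trimethylchroman-4-one | COc1c(C)c(O)cc(O)c1Cc1c(O)c(C)c(O)c2c1OC(C)(C)CC2=O
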